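The dihydropyranone is read as a vinylogous ester: the O1–C2 bond is the former C=O of an aldehyde, and C3–C4(=O)–C5=C6(CH3) is a four-carbon 1-methoxy-3-silyloxy diene of the acetylacetone oxidation level. Everything rests on cutting C2–C3 and O1–C6. The key step, an (S)-BINOL–Ti(IV)-catalysed formal hetero-Diels–Alder reaction (enantioselective Mukaiyama aldol, then acid-induced 6-endo cyclisation with loss of methanol), joins two achiral acyclic partners, closes the only ring and sets the only stereocentre (C2, R) in one operation. Its precursors are nervonaldehyde, which carries the complete Z-tricosenyl chain, and a 4-methyl Danishefsky-type diene.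

Key step: step 3

Remark: the stereocentre of the target is R by CIP analysis of the structure; methyl nervonate and 4-methoxypent-3-en-2-one are taken as commercial materials of (Z)- and (E)-geometry.

Step 1
Reactants: 1 methyl (15Z)-tetracos-15-enoate (methyl nervonate)
Product: 3 (15Z)-tetracos-15-enal, via aluminium hemiacetal 2 (not isolated)
Conditions: DIBAL-H (1.05 equiv), CH2Cl2, −78 °C; MeOH quench, aq. Rochelle salt
Reagents that add atoms: none
Why: Partial DIBAL-H reduction of an ester works because the tetrahedral aluminium hemiacetal 2 is stable at −78 °C and releases the aldehyde only on aqueous work-up, while the isolated Z-olefin is not hydroaluminated at this temperature.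

Step 2
Reactants: 4 (3E)-4-methoxypent-3-en-2-one
Product: 6 (3E)-4-methoxy-2-(trimethylsilyloxy)penta-1,3-diene, via lithium dienolate 5 (not isolated)
Conditions: LDA (commercial solution, 1.1 equiv), THF, −78 °C; TMSCl (1.2 equiv), −78 °C → rt; pentane, filtration, distillation
Reagents that add atoms: chlorotrimethylsilane (TMSCl), C[Si](C)(C)Cl
Why: Kinetic enolisation of the vinylogous ester at the α'-methyl group and O-silylation of the cross-conjugated dienolate 5 (silyl enol ether formation) should give the 2-silyloxy diene, whose enol ether geometry has no bearing on the next step.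

Step 3
Reactants: 3 (15Z)-tetracos-15-enal; 6 (3E)-4-methoxy-2-(trimethylsilyloxy)penta-1,3-diene
Product: 10 (2R)-6-methyl-2-[(14Z)-tricos-14-en-1-yl]-2,3-dihydro-4H-pyran-4-one (target), via silyl aldol 7 (not isolated), via hydroxy enone 8 (not isolated), via mixed ketal 9 (not isolated)
Conditions: (S)-BINOL (20 mol %), Ti(OiPr)4 (10 mol %), 4 Å MS, Et2O, −20 °C; then TFA (cat.), CH2Cl2, 0 °C; aq. NaHCO3
Reagents that add atoms: none
Why: Mechanism: the (S)-BINOL–Ti(IV) Lewis acid binds aldehyde 3 and the C1 terminus of silyl dienol ether 6 adds to its Si face through an open Mukaiyama aldol transition state, silyl transfer giving (R)-β-silyloxy enone 7 and releasing the catalyst; TFA then cleaves the silyl ether (8), the free hydroxyl adds to the methoxy-bearing β-carbon of the enone to give mixed ketal 9, and loss of methanol regenerates the vinylogous ester as the ring C5=C6 enone of 10. The closest known reaction type is the BINOL–Ti-catalysed Mukaiyama aldol/cyclisation (formal hetero-Diels–Alder reaction) of Danishefsky-type 1-methoxy-3-silyloxy dienes with aliphatic aldehydes. The six-membered ring closes by O1–C6 bond formation in a 6-endo-trig oxa-Michael addition followed by β-elimination (addition–elimination at a vinylogous ester), the C2–C3 bond having been made in the aldol event. The only stereocentre, ring C2, is set in the aldol event under catalyst control and is not touched by the ring closure because its C–O bond is already in place. The step needs enantiofacial selectivity on an unbranched aldehyde (chiral Lewis acid at low temperature), reaction of the diene at C1 only (the silyl enol ether terminus is the sole nucleophilic carbon) and survival of the isolated Z-olefin (inert to Ti(IV) and to brief TFA treatment). The pairing of the (S)-ligand with Si-face attack is assigned by analogy with the allylation and aldol reactions of this catalyst and would be confirmed on a trial run by Mosher correlation, the (R)-ligand being equally available.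

Compound list
1 | methyl (15Z)-tetracos-15-enoate (methyl nervonate) | CCCCCCCC/C=C\CCCCCCCCCCCCCC(=O)OC | starting material
2 | diisobutyl{[(15Z)-1-methoxytetracos-15-en-1-yl]oxy}alumane (aluminium hemiacetal, racemic at C1) | CCCCCCCC/C=C\CCCCCCCCCCCCCC(OC)O[Al](CC(C)C)CC(C)C | intermediate
3 | (15Z)-tetracos-15-enal (nervonaldehyde) | CCCCCCCC/C=C\CCCCCCCCCCCCCC=O | intermediate
4 | (3E)-4-methoxypent-3-en-2-one | CC(=O)/C=C(\C)OC | starting material
5 | lithium (3E)-4-methoxypenta-1,3-dien-2-olate | [Li]OC(=C)/C=C(\C)OC | intermediate
6 | (3E)-4-methoxy-2-(trimethylsilyloxy)penta-1,3-diene | C=C(O[Si](C)(C)C)/C=C(\C)OC | intermediate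
7 | (2E,6R,20Z)-2-methoxy-6-(trimethylsilyloxy)nonacosa-2,20-dien-4-one | CCCCCCCC/C=C\CCCCCCCCCCCCC[C@@H](O[Si](C)(C)C)CC(=O)/C=C(\C)OC | intermediate
8 | (2E,6R,20Z)-6-hydroxy-2-methoxynonacosa-2,20-dien-4-one | CCCCCCCC/C=C\CCCCCCCCCCCCC[C@@H](O)CC(=O)/C=C(\C)OC | intermediate
9 | (6R)-2-methoxy-2-methyl-6-[(14Z)-tricos-14-en-1-yl]oxan-4-one (mixture of C2 epimers) | CCCCCCCC/C=C\CCCCCCCCCCCCC[C@@H]1CC(=O)CC(C)(OC)O1 | intermediate
10 | (2R)-6-methyl-2-[(14Z)-tricos-14-en-1-yl]-2,3-dihydro-4H-pyran-4-one | CCCCCCCC/C=C\CCCCCCCCCCCCC[C@@H]1CC(=O)C=C(C)O1 | target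

Total step count: 3.
Longest linear sequence: 2 steps (1 → 3 → 10, steps 1 and 3); step 2 prepares the diene in a separate one-step branch.

Steps most likely to fail

Step 3 (key step). The catalyst may discriminate the faces of an unbranched aldehyde poorly, turnover may stall because the C24 aldehyde is sparingly soluble in cold ether, and the TFA stage may erode enantiopurity through reversible ring opening (retro-oxa-Michael). The fallback sets out from 3 and comes back at 10; it fixes the stereocentre by reagent control before any ring chemistry. Allylboration of 3 with the allylborane generated from (−)-B-methoxydiisopinocampheylborane (the (+)-α-pinene series) and allylmagnesium bromide (Et2O, −78 °C; NaOH/H2O2 work-up) is expected to deliver allyl to the Si face and give (4R,18Z)-heptacosa-1,18-dien-4-ol F1; the antipodal reagent is available should a trial run show the opposite sense. Acetylation (Ac2O, pyridine, DMAP) should give (4R,18Z)-heptacosa-1,18-dien-4-yl acetate F2. Tsuji–Wacker oxidation (PdCl2 cat., CuCl, O2, DMF–H2O), selective for the terminal olefin over the internal Z-olefin, should give (4R,18Z)-2-oxoheptacos-18-en-4-yl acetate F3. LiHMDS (THF, −78 °C) forms the kinetic methyl enolate, which takes up the neighbouring acetyl group in an intramolecular Claisen condensation to give the lactol (6R)-2-hydroxy-2-methyl-6-[(14Z)-tricos-14-en-1-yl]oxan-4-one F4, and catalytic TsOH dehydrates it to 10.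

Step 2. Deprotonation may compete at the γ-methyl group (C5) of the vinylogous ester, and the silyl dienol ether may hydrolyse during isolation. The fallback sets out from 3 and comes back at 10 without passing through 6; the nucleophile is redesigned so that the site of enolisation no longer matters. Commercial 4-(trimethylsilyloxy)pent-3-en-2-one is treated with LDA and TMSCl (THF, −78 °C). Because of the symmetry of the acetylacetone skeleton, deprotonation at either methyl group leads to the same constitution, 2,4-bis(trimethylsilyloxy)penta-1,3-diene F5 (drawn as the 3Z isomer; the geometry has no bearing on the aldol), which is used crude. The same (S)-BINOL–Ti(IV) aldol with 3, followed by mild acidic desilylation, should give (6R,20Z)-6-hydroxynonacos-20-ene-2,4-dione F6. Acid-catalysed cyclodehydration (TsOH, CH2Cl2) then closes the ring to 10.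

Step 1. The aluminium hemiacetal may collapse before the quench and be reduced further, or the reduction may stop short, leaving ester, aldehyde and alcohol of almost identical polarity. The fallback sets out from 1 and comes back at 3. Exhaustive reduction with LiAlH4 (THF, 0 °C) gives (15Z)-tetracos-15-en-1-ol F7, which can be purified by crystallisation. Oxidation with Dess–Martin periodinane (CH2Cl2, NaHCO3) then gives 3.

Further compounds
F1 | step 3 | (4R,18Z)-heptacosa-1,18-dien-4-ol | CCCCCCCC/C=C\CCCCCCCCCCCCC[C@@H](O)CC=C
F2 | step 3 | (4R,18Z)-heptacosa-1,18-dien-4-yl acetate | CCCCCCCC/C=C\CCCCCCCCCCCCC[C@@H](OC(C)=O)CC=C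
F3 | step 3 | (4R,18Z)-2-oxoheptacos-18-en-4-yl acetate | CCCCCCCC/C=C\CCCCCCCCCCCCC[C@@H](OC(C)=O)CC(C)=O
F4 | step 3 | (6R)-2-hydroxy-2-methyl-6-[(14Z)-tricos-14-en-1-yl]oxan-4-one (lactol, anomeric mixture) | CCCCCCCC/C=C\CCCCCCCCCCCCC[C@@H]1CC(=O)CC(C)(O)O1
F5 | step 2 | (3Z)-2,4-bis(trimethylsilyloxy)penta-1,3-diene | C=C(O[Si](C)(C)C)/C=C(/C)O[Si](C)(C)C
F6 | step 2 | (6R,20Z)-6-hydroxynonacos-20-ene-2,4-dione | CCCCCCCC/C=C\CCCCCCCCCCCCC[C@@H](O)CC(=O)CC(C)=O
F7 | step 1 | (15Z)-tetracos-15-en-1-ol | CCCCCCCC/C=C\CCCCCCCCCCCCCCO
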